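52.0% of a charge of 1.5 M: that is where dissolved substrate stood in the gamma run at 2.50 h, and at 3.00 h it still read 51.5%.

- gamma: solid substrate 1.5 M; gas 200 mM (held); run made earlier
- flask: solid substrate 2.2 M; gas 200 mM (held); time 10 h

gamma run (percent of the solid substrate charged)

| time / h | target / % | dissolved substrate / % |
|---|---|---|
| 0.417 | 0.9 | 20.9 |
| 1.33 | 11.7 | 43.1 |
| 2.50 | 23.5 | 52.0 |
| 3.00 | 27.2 | 51.5 |
| 5.00 | 34.9 | 21.7 |
| 6.00 | 34.3 | 14.0 |
| 8.00 | 32.5 | 3.6 |

(scatter of a reading: 1 percentage point)

- amount of target at 10 h, in percent of the solid substrate charged
- concentration of dissolved substrate in solution at 5.0 h, in percent of saturation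
- the change that raises the amount of target at 10 h, in percent of the solid substrate charged most ("none" if none brings more than 2 percentage points) (Thursday's / Monday's / Sunday's / Saturday's / none)
- amount of target at 10 h, in percent of the solid substrate charged, after Monday's

- solid substrate is a solid; its amount is given per volume of the solution
- at the start none of the gas is in solution
- at the start none of the solid substrate is in solution
- dissolved substrate means what is dissolved; the solid is not counted in it

- Thursday's: doubling the saturation concentration of gas, all else as stated
- Monday's: doubling the transfer coefficient of the gas, all else as stated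
- Sunday's: doubling the dissolution coefficient of the solid substrate, all else as stated
- Saturday's: doubling the solubility of the solid substrate, all else as stated

What do those two gamma readings say? That dissolved substrate had stopped rising, since they differ by less than the scatter of 1 percentage point. I read this as solid feeding the solution as fast as the solution is drained.

And what do you do with that? I take the balance as settled, a resting state, and reckon with the level it leaves, the resting level of dissolved substrate, 0.780 M.

Why carry it as a concentration and not as a percentage? I assume that neither feed nor drain counts how much solid lies there, so long as some does. The flask's larger charge then buys a longer stay at this level, not a higher one. As a fraction of the flask's charge the level is 35.5%, lower than in gamma.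

Does the solid in the flask last until 5.0 h? That is the weak spot. Gamma held its level at least until 3.00 h, so its feed averaged at most 0.500 M h⁻¹ over that stretch. At that average the flask's charge lasts 4.40 h, which falls short. But the average contains the quick early filling, and the feed at the level is slower, so I commit to solid just reaching 5.0 h and dissolved substrate still near 35.5% of the charge.

The forecast gave 27%, 43%, Thursday's and 29%, and said “In the flask, 2.2 M should last until about 4.5 h”, an earlier end of the solid than in my reckoning.

The flask gives 28.0%, 60.2%, Thursday's and 28.0%.

    dissolved substrate + partner → target (k = 4.73 × 10⁻⁴ M⁻¹ s⁻¹)
    gas ⇌ partner, rate k2*(csat - [partner]) (kL = 0.0639 s⁻¹)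
    dissolved substrate + target → side product (k = 5.54 × 10⁻⁵ M⁻¹ s⁻¹)
    solid substrate ⇌ dissolved substrate, rate k4*(cs4 - [dissolved substrate]) while solid is left; crystals form when [dissolved substrate] > cs4 (solubility = 1.30 M, k = 1.88 × 10⁻⁴ s⁻¹)
    2 partner → self-condensation product (k = 1.58 × 10⁻⁴ M⁻¹ s⁻¹)
    target ⇌ isomer of the product (K = 1.32, k = 6.20 × 10⁻⁵ s⁻¹)

At 5.00 h the flask held 35.6% of its charge as dissolved substrate, with 2.33% still solid, against the 35.5% reckoned. The neighbouring flask with 1.3 M of solid substrate takes the same reckoning: the level is 60.0% of its charge, a larger share than the 35.5% of the flask. At 10.0 h that neighbour holds 0% solid, 2.45% dissolved substrate, 32.2% target and 31.4% side product.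

The readings come from a simulation for an exercise; scatter was added.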